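**Plan**
Retrosynthesis first removes the benzyl group from the ring-B carboxyl, then cuts both bonds at the depside carbonyl: ring-A C1–C(=O) and C(=O)–O4 of ring B.
The feature that allows this is that the ester carbonyl carbon, sitting between C1 of the 2,4-dimethoxy-6-pentylphenyl ring (ring A) and the phenolic oxygen at C4 of the 2-methoxy-6-propylbenzoate ring (ring B), is a single one-carbon unit that carbon monoxide can supply.
Ring A is traced back through its C–I bond and two O–methyl bonds to olivetol; ring B through its benzyl ester, 2-O-methyl and C1 carboxyl carbon (introduced as a formyl group) to 5-propylresorcinol.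
Forward: no ring is built, both arenes are bought; ring A is methylated and iodinated, ring B is formylated, 4-O-protected, 2-O-methylated, oxidised, benzylated and unmasked, then the halves are joined by carbonylation and the benzyl ester is hydrogenolysed.
Stereochemistry: the target has no stereocentre or other stereo-element, so nothing has to be set or preserved.

Key step: step 9

Assumption: the target is achiral, so the "single enantiomer" is simply the one constitution drawn; olivetol and 5-propylresorcinol are taken as commercial.

**Route**

Step 1
Reactants: 1 olivetol (5-pentylbenzene-1,3-diol)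
Product: 2 1,3-dimethoxy-5-pentylbenzene
Conditions: MeI (3 equiv), K2CO3 (4 equiv), acetone, reflux
Reagents that add atoms: iodomethane, CI
Why: Williamson ether synthesis; carbonate deprotonates both phenols and each phenoxide displaces iodide from MeI, with no competing nucleophilic site in the molecule.

Step 2
Reactants: 2 1,3-dimethoxy-5-pentylbenzene
Product: 3 2-iodo-1,5-dimethoxy-3-pentylbenzene
Conditions: NIS (1.0 equiv), MeCN, 0 °C to rt, dark
Reagents that add atoms: N-iodosuccinimide, O=C1CCC(=O)N1I
Why: Electrophilic aromatic iodination; the carbon ortho to one methoxy, para to the other and next to the pentyl chain should be attacked in preference to the carbon squeezed between two methoxy groups, and one equivalent at low temperature limits a second iodination.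

Step 3
Reactants: 4 5-propylresorcinol (5-propylbenzene-1,3-diol)
Product: 6 2,4-dihydroxy-6-propylbenzaldehyde, via iminium chloride 5 (not isolated)
Conditions: POCl3 (1.3 equiv), DMF, 0 °C to rt; then H2O, 50 °C
Reagents that add atoms: N,N-dimethylformamide, CN(C)C=O (formyl carbon); water, O (carbonyl oxygen)
Why: Vilsmeier–Haack formylation; the chloroiminium ion attacks para to one hydroxyl and ortho to the other (the carbon next to propyl), as is established for orcinol and olivetol, and water hydrolyses the aryl iminium salt to the aldehyde.

Step 4
Reactants: 6 2,4-dihydroxy-6-propylbenzaldehyde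
Product: 7 2-hydroxy-4-(methoxymethoxy)-6-propylbenzaldehyde
Conditions: MOMCl (1.05 equiv), i-Pr2NEt (1.5 equiv), CH2Cl2, 0 °C
Reagents that add atoms: chloromethyl methyl ether, COCCl
Why: Selective O-alkylation (MOM acetal formation); the 2-hydroxyl is tied up in a hydrogen bond to the formyl oxygen, so one equivalent of reagent should alkylate only the free, more acidic 4-hydroxyl.

Step 5
Reactants: 7 2-hydroxy-4-(methoxymethoxy)-6-propylbenzaldehyde
Product: 8 2-methoxy-4-(methoxymethoxy)-6-propylbenzaldehyde
Conditions: MeI (2 equiv), K2CO3 (2 equiv), DMF, 40 °C
Reagents that add atoms: iodomethane, CI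
Why: Williamson methylation of the remaining chelated phenol under slightly more forcing carbonate/DMF conditions, to which the MOM acetal and the aldehyde are inert.

Step 6
Reactants: 8 2-methoxy-4-(methoxymethoxy)-6-propylbenzaldehyde
Product: 9 2-methoxy-4-(methoxymethoxy)-6-propylbenzoic acid
Conditions: NaClO2, NaH2PO4, 2-methyl-2-butene (excess), t-BuOH/THF/H2O, 0 °C to rt
Reagents that add atoms: sodium chlorite, [Na+].[O-]Cl=O
Why: Pinnick (Lindgren) oxidation; chlorous acid adds to the aldehyde and fragments to the acid, the alkene scavenger traps the hypochlorous acid before it can chlorinate the electron-rich ring, and the phosphate buffer is mild enough to spare the MOM acetal.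

Step 7
Reactants: 9 2-methoxy-4-(methoxymethoxy)-6-propylbenzoic acid; 10 benzyl bromide
Product: 11 benzyl 2-methoxy-4-(methoxymethoxy)-6-propylbenzoate
Conditions: K2CO3 (1.5 equiv), DMF, rt
Reagents that add atoms: benzyl bromide (10), BrCc1ccccc1
Why: Carboxylate O-alkylation (SN2 at the benzylic carbon), which is not slowed by the two ortho substituents that would block an acyl-substitution esterification.

Step 8
Reactants: 11 benzyl 2-methoxy-4-(methoxymethoxy)-6-propylbenzoate
Product: 12 benzyl 4-hydroxy-2-methoxy-6-propylbenzoate
Conditions: HCl (cat.), MeOH, 45 °C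
Reagents that add atoms: none
Why: Acid-catalysed acetal exchange (MOM cleavage) releases the phenol while the formaldehyde unit leaves as its dimethyl acetal; the di-ortho-substituted benzyl ester is shielded from transesterification and the aryl methyl ether is inert.

Step 9
Reactants: 3 2-iodo-1,5-dimethoxy-3-pentylbenzene; 13 carbon monoxide; 12 benzyl 4-hydroxy-2-methoxy-6-propylbenzoate
Product: 14 benzyl 4-[(2,4-dimethoxy-6-pentylbenzoyl)oxy]-2-methoxy-6-propylbenzoate
Conditions: Pd(OAc)2 (5 mol %), Xantphos (7.5 mol %), Et3N (3 equiv), CO (1 atm, balloon), toluene, 90 °C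
Reagents that add atoms: carbon monoxide (13), [C-]#[O+]
Why: Palladium(0) adds oxidatively into the C–I bond of 3, CO inserts into the aryl–palladium bond to give an aroyl-palladium(II) iodide, triethylamine delivers 12 to the metal as its phenoxide, and acyl–oxygen reductive elimination releases the aryl ester and returns palladium(0), the HI ending as the ammonium iodide. The closest known reaction type is the palladium-catalysed aryloxycarbonylation of aryl iodides with phenols under atmospheric CO. No ring closes and no stereocentre is created; the two new skeletal bonds are ring-A C1–C(=O) and C(=O)–O4 of ring B. The step needs carbonylative coupling to win over direct diaryl ether formation and over hydrodeiodination, and the crowded, electron-rich di-ortho-substituted aryl-palladium secures this because CO insertion relieves its strain and is far faster than aryl–oxygen reductive elimination. The ester bond is made at the metal, not through a tetrahedral intermediate at the hindered carbonyl, and the phenol of 12 is flanked only by hydrogens and acidified by its para ester, so it is readily available as the phenoxide under mild amine base. The benzyl ester and methyl ethers are spectators.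

Step 10
Reactants: 14 benzyl 4-[(2,4-dimethoxy-6-pentylbenzoyl)oxy]-2-methoxy-6-propylbenzoate
Product: 15 4-[(2,4-dimethoxy-6-pentylbenzoyl)oxy]-2-methoxy-6-propylbenzoic acid
Conditions: H2 (1 atm), 10% Pd/C, EtOAc, rt
Reagents that add atoms: none
Why: Catalytic hydrogenolysis of the benzylic C–O bond frees the carboxylic acid as toluene is lost, while the aryl ester of the depside, the methyl ethers and both arenes are untouched under these mild conditions.

**Compound list**
1 | olivetol (5-pentylbenzene-1,3-diol) | CCCCCc1cc(O)cc(O)c1 | starting material
2 | 1,3-dimethoxy-5-pentylbenzene | CCCCCc1cc(OC)cc(OC)c1 | intermediate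
3 | 2-iodo-1,5-dimethoxy-3-pentylbenzene | CCCCCc1cc(OC)cc(OC)c1I | intermediate
4 | 5-propylresorcinol (5-propylbenzene-1,3-diol) | CCCc1cc(O)cc(O)c1 | starting material
5 | [(2,4-dihydroxy-6-propylphenyl)methylidene]dimethylammonium chloride | CCCc1cc(O)cc(O)c1C=[N+](C)C.[Cl-] | intermediate (not isolated)
6 | 2,4-dihydroxy-6-propylbenzaldehyde | CCCc1cc(O)cc(O)c1C=O | intermediate
7 | 2-hydroxy-4-(methoxymethoxy)-6-propylbenzaldehyde | CCCc1cc(OCOC)cc(O)c1C=O | intermediate
8 | 2-methoxy-4-(methoxymethoxy)-6-propylbenzaldehyde | CCCc1cc(OCOC)cc(OC)c1C=O | intermediate
9 | 2-methoxy-4-(methoxymethoxy)-6-propylbenzoic acid | CCCc1cc(OCOC)cc(OC)c1C(=O)O | intermediate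
10 | benzyl bromide | BrCc1ccccc1 | starting material
11 | benzyl 2-methoxy-4-(methoxymethoxy)-6-propylbenzoate | CCCc1cc(OCOC)cc(OC)c1C(=O)OCc1ccccc1 | intermediate
12 | benzyl 4-hydroxy-2-methoxy-6-propylbenzoate | CCCc1cc(O)cc(OC)c1C(=O)OCc1ccccc1 | intermediate
13 | carbon monoxide | [C-]#[O+] | starting material
14 | benzyl 4-[(2,4-dimethoxy-6-pentylbenzoyl)oxy]-2-methoxy-6-propylbenzoate | CCCCCc1cc(OC)cc(OC)c1C(=O)Oc1cc(CCC)c(C(=O)OCc2ccccc2)c(OC)c1 | intermediate
15 | 4-[(2,4-dimethoxy-6-pentylbenzoyl)oxy]-2-methoxy-6-propylbenzoic acid | CCCCCc1cc(OC)cc(OC)c1C(=O)Oc1cc(CCC)c(C(=O)O)c(OC)c1 | target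

**Step count**
Total steps: 10.
Longest linear sequence: 8 steps (5-propylresorcinol through steps 3–10); the ring-A branch contributes steps 1–2.

**Steps most likely to fail**

Step 9. Capture of the crowded aroyl-palladium by the phenoxide may be too slow, so that hydrodeiodination and precipitation of palladium black outrun ester formation. Fallback: setting out from 3, iodine–lithium exchange (n-BuLi, THF, −78 °C) should give 2,4-dimethoxy-6-pentylphenyllithium F1, which is quenched with dry CO2 and acidified to 2,4-dimethoxy-6-pentylbenzoic acid F2. Treating F2 and phenol 12 with trifluoroacetic anhydride in toluene at rt should form 2,4-dimethoxy-6-pentylbenzoic trifluoroacetic anhydride F3 in the flask. Its acylium-like reactivity tolerates the two ortho substituents, and it should acylate 12 to give 14, where the route is rejoined.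

Step 6. Hypochlorous acid may escape the scavenger and chlorinate the electron-rich ring, or the MOM acetal may be lost in the acidic buffer. Fallback: the carboxyl carbon is introduced at the acid oxidation level so that no aldehyde oxidation is needed. Setting out from 4, C-carboxylation with methyl magnesium carbonate (DMF, 120 °C, acidic work-up) should give 2,4-dihydroxy-6-propylbenzoic acid F4, provided carboxylation goes to the same ring carbon as the formylation; this regiochemistry is the weak point of the fallback and would need confirming. Selective carboxylate benzylation (BnBr, KHCO3, DMF) should give benzyl 2,4-dihydroxy-6-propylbenzoate F5. MOMCl/i-Pr2NEt on the non-chelated 4-hydroxyl should give benzyl 2-hydroxy-4-(methoxymethoxy)-6-propylbenzoate F6. Methylation (MeI, K2CO3, DMF) then returns to the route at 11.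

Step 2. Iodination may leak to the carbon between the two methoxy groups, or the still-activated ring may be iodinated a second time. Fallback: the halogen is placed by bromination and the iodide is then made by halogen exchange instead of C–H iodination. Setting out from 2, NBS (CH2Cl2, 0 °C) should give 2-bromo-1,5-dimethoxy-3-pentylbenzene F7, which is purified. Copper-catalysed aromatic Finkelstein exchange (NaI, CuI cat., trans-N,N′-dimethylcyclohexane-1,2-diamine, dioxane, 110 °C) should then convert it into 3, where the route is rejoined.

**Further compounds**
F1 | step 9 | 2,4-dimethoxy-6-pentylphenyllithium | CCCCCc1cc(OC)cc(OC)c1[Li]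
F2 | step 9 | 2,4-dimethoxy-6-pentylbenzoic acid | CCCCCc1cc(OC)cc(OC)c1C(=O)O
F3 | step 9 | 2,4-dimethoxy-6-pentylbenzoic trifluoroacetic anhydride | CCCCCc1cc(OC)cc(OC)c1C(=O)OC(=O)C(F)(F)F
F4 | step 6 | 2,4-dihydroxy-6-propylbenzoic acid | CCCc1cc(O)cc(O)c1C(=O)O
F5 | step 6 | benzyl 2,4-dihydroxy-6-propylbenzoate | CCCc1cc(O)cc(O)c1C(=O)OCc1ccccc1
F6 | step 6 | benzyl 2-hydroxy-4-(methoxymethoxy)-6-propylbenzoate | CCCc1cc(OCOC)cc(O)c1C(=O)OCc1ccccc1
F7 | step 2 | 2-bromo-1,5-dimethoxy-3-pentylbenzene | CCCCCc1cc(OC)cc(OC)c1Br
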